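**Retrosynthetic overview**

1. The target comes from its phenol O-benzyl ether by a final hydrogenolysis. Both arenes and the oxazolidinone auxiliary are bought, so the γ-butyrolactone is the only ring built, and it is closed in the second-to-last step.
2. The lactone comes from a γ-hydroxy tert-butyl ester (acid lactonisation, then base equilibration of C3 to trans), which comes from an imide/ester succinate (LiBH4 cleaves only the imide).
3. The key C3–C4 bond (the lignan 8–8′ bond) comes from oxidative heterocoupling of two lithium enolates with trivalent iron. Both α-carbons are nucleophilic; one enolate is oxidised to an electrophilic α-carbonyl radical (an enolonium equivalent), and the Evans auxiliary on the syringyl half sets C4.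
4. The coupling partners come from 4-(benzyloxy)-3,5-dimethoxybenzaldehyde plus Meldrum's acid (reductive Knoevenagel, then N-acylation of the auxiliary) and from 3-(3,4,5-trimethoxyphenyl)propanoic acid (tert-butyl ester).

Assumption: 4-(benzyloxy)-3,5-dimethoxybenzaldehyde is taken as a catalogue compound (otherwise it is one benzylation away from syringaldehyde).

**Route**

Step 1
Reactants: 1 4-(benzyloxy)-3,5-dimethoxybenzaldehyde; 2 2,2-dimethyl-1,3-dioxane-4,6-dione (Meldrum's acid)
Product: 6 3-[4-(benzyloxy)-3,5-dimethoxyphenyl]propanoic acid, via benzylidene Meldrum's acid 3 (not isolated), via benzyl Meldrum's acid 4 (not isolated), via benzylmalonic acid 5 (not isolated)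
Conditions: HCO2H/Et3N (5:2), 95–100 °C, 4 h; then aq. HCl
Reagents that add atoms: water, O (the water released in the condensation re-enters when the dioxanedione ring is hydrolysed; formic acid gives only hydride)
Why: Knoevenagel condensation of 1 with Meldrum's acid, conjugate hydride transfer from formate to the arylidene and hydrolysis–decarboxylation of the reduced adduct run in one pot (reductive Knoevenagel alkylation), the aryl benzyl ether being inert to formate without palladium and no stereocentre being formed.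

Step 2
Reactants: 6 3-[4-(benzyloxy)-3,5-dimethoxyphenyl]propanoic acid; 7 (4S)-4-benzyl-1,3-oxazolidin-2-one
Product: 9 (4S)-4-benzyl-3-{3-[4-(benzyloxy)-3,5-dimethoxyphenyl]propanoyl}-1,3-oxazolidin-2-one, via mixed pivalic anhydride 8 (not isolated)
Conditions: PivCl (1.1 equiv), Et3N (2.5 equiv), THF, −20 °C; then LiCl (1.1 equiv), 7, −20 °C → rt
Reagents that add atoms: pivaloyl chloride, CC(C)(C)C(Cl)=O (its acyl group is carried by intermediate 8 only; none of its atoms stay in 9)
Why: the acid is activated as its mixed pivalic anhydride, which the LiCl-activated oxazolidinone attacks at the less hindered carbonyl (mixed-anhydride N-acylation), the auxiliary stereocentre being bought and not touched.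

Step 3
Reactants: 10 3-(3,4,5-trimethoxyphenyl)propanoic acid
Product: 11 tert-butyl 3-(3,4,5-trimethoxyphenyl)propanoate
Conditions: t-BuOC(=NH)CCl3 (2 equiv), CH2Cl2/cyclohexane, rt
Reagents that add atoms: tert-butyl 2,2,2-trichloroacetimidate, CC(C)(C)OC(=N)C(Cl)(Cl)Cl
Why: the carboxylic acid protonates the imidate, which then passes its tert-butyl group to the carboxylate without added Lewis acid (trichloroacetimidate esterification), giving the bulky ester needed for clean enolisation in step 4 and for chemoselectivity in step 5.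

Step 4
Reactants: 9 (4S)-4-benzyl-3-{3-[4-(benzyloxy)-3,5-dimethoxyphenyl]propanoyl}-1,3-oxazolidin-2-one; 11 tert-butyl 3-(3,4,5-trimethoxyphenyl)propanoate
Product: 14 tert-butyl (3R)-3-[4-(benzyloxy)-3,5-dimethoxybenzyl]-4-[(4S)-4-benzyl-2-oxo-1,3-oxazolidin-3-yl]-4-oxo-2-(3,4,5-trimethoxybenzyl)butanoate (mixture of C2 epimers), via imide lithium enolate 12 (not isolated), via ester lithium enolate 13 (not isolated)
Conditions: 9 (1.0 equiv), 11 (1.2 equiv), LiN(i-Pr)2 (2.3 equiv, commercial solution), THF, −78 °C, 40 min; then Fe(acac)3 (2.2 equiv), −78 °C → rt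
Reagents that add atoms: LiN(i-Pr)2, CC(C)N([Li])C(C)C (its lithium is carried by intermediates 12 and 13 only; no reagent atom other than hydrogen stays in 14)
Why: trivalent iron oxidises the more electron-rich ester enolate 13 by one electron to an electrophilic α-carbonyl radical (an enolonium equivalent), which the chelated Z-imide enolate 12 captures on the face away from the auxiliary's benzyl group, setting C3 as R, before a second trivalent iron oxidises the resulting ketyl (oxidative enolate heterocoupling); C2 forms as a mixture and is corrected in step 6.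

Step 5
Reactants: 14 tert-butyl (3R)-3-[4-(benzyloxy)-3,5-dimethoxybenzyl]-4-[(4S)-4-benzyl-2-oxo-1,3-oxazolidin-3-yl]-4-oxo-2-(3,4,5-trimethoxybenzyl)butanoate
Product: 15 tert-butyl (3R)-3-[4-(benzyloxy)-3,5-dimethoxybenzyl]-4-hydroxy-2-(3,4,5-trimethoxybenzyl)butanoate (mixture of C2 epimers)
Conditions: LiBH4 (2 equiv), H2O (1 equiv), THF/Et2O, 0 °C
Reagents that add atoms: none
Why: the exocyclic imide carbonyl, activated by lithium chelation and weak amide resonance, is reduced by LiBH4 much faster than the hindered tert-butyl ester (chemoselective reductive removal of an Evans auxiliary), so C3 is untouched and 7 is recovered.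

Step 6
Reactants: 15 tert-butyl (3R)-3-[4-(benzyloxy)-3,5-dimethoxybenzyl]-4-hydroxy-2-(3,4,5-trimethoxybenzyl)butanoate
Product: 17 (3R,4R)-4-[4-(benzyloxy)-3,5-dimethoxybenzyl]-3-(3,4,5-trimethoxybenzyl)oxolan-2-one, via lactone C3-epimer mixture 16 (not isolated)
Conditions: p-TsOH·H2O (0.2 equiv), toluene, 80 °C; then DBU (2 equiv), 100 °C
Reagents that add atoms: none
Why: acid-catalysed loss of the tert-butyl group as isobutene (plus water) with 5-exo lactonisation closes the ring, and DBU then equilibrates the enolisable C3 centre to the favoured trans (3R,4R) isomer while C4, which has no acidic proton, is retained (acid lactonisation followed by thermodynamic epimerisation).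

Step 7
Reactants: 17 (3R,4R)-4-[4-(benzyloxy)-3,5-dimethoxybenzyl]-3-(3,4,5-trimethoxybenzyl)oxolan-2-one
Product: 18 (3R,4R)-4-(4-hydroxy-3,5-dimethoxybenzyl)-3-(3,4,5-trimethoxybenzyl)oxolan-2-one
Conditions: H2 (1 atm), 10% Pd/C, EtOAc/EtOH, rt
Reagents that add atoms: none
Why: the benzylic C–O bond of the aryl benzyl ether is cleaved by catalytic hydrogenolysis while the lactone, the methyl ethers and both stereocentres are inert under these neutral conditions.

**Compound list**

1 | 4-(benzyloxy)-3,5-dimethoxybenzaldehyde | COc1cc(C=O)cc(OC)c1OCc1ccccc1 | starting material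
2 | 2,2-dimethyl-1,3-dioxane-4,6-dione (Meldrum's acid) | CC1(C)OC(=O)CC(=O)O1 | starting material
3 | 5-[4-(benzyloxy)-3,5-dimethoxybenzylidene]-2,2-dimethyl-1,3-dioxane-4,6-dione | COc1cc(C=C2C(=O)OC(C)(C)OC2=O)cc(OC)c1OCc1ccccc1 | intermediate (not isolated)
4 | 5-[4-(benzyloxy)-3,5-dimethoxybenzyl]-2,2-dimethyl-1,3-dioxane-4,6-dione | COc1cc(CC2C(=O)OC(C)(C)OC2=O)cc(OC)c1OCc1ccccc1 | intermediate (not isolated)
5 | 2-[4-(benzyloxy)-3,5-dimethoxybenzyl]propanedioic acid | COc1cc(CC(C(=O)O)C(=O)O)cc(OC)c1OCc1ccccc1 | intermediate (not isolated)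
6 | 3-[4-(benzyloxy)-3,5-dimethoxyphenyl]propanoic acid | COc1cc(CCC(=O)O)cc(OC)c1OCc1ccccc1 | intermediate
7 | (4S)-4-benzyl-1,3-oxazolidin-2-one | O=C1N[C@@H](Cc2ccccc2)CO1 | starting material
8 | 3-[4-(benzyloxy)-3,5-dimethoxyphenyl]propanoic 2,2-dimethylpropanoic anhydride | COc1cc(CCC(=O)OC(=O)C(C)(C)C)cc(OC)c1OCc1ccccc1 | intermediate (not isolated)
9 | (4S)-4-benzyl-3-{3-[4-(benzyloxy)-3,5-dimethoxyphenyl]propanoyl}-1,3-oxazolidin-2-one | COc1cc(CCC(=O)N2[C@@H](Cc3ccccc3)COC2=O)cc(OC)c1OCc1ccccc1 | intermediate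
10 | 3-(3,4,5-trimethoxyphenyl)propanoic acid | COc1cc(CCC(=O)O)cc(OC)c1OC | starting material
11 | tert-butyl 3-(3,4,5-trimethoxyphenyl)propanoate | COc1cc(CCC(=O)OC(C)(C)C)cc(OC)c1OC | intermediate
12 | lithium Z-enolate of 9 (OLi cis to the arylmethyl group) | COc1cc(C/C=C(\O[Li])N2[C@@H](Cc3ccccc3)COC2=O)cc(OC)c1OCc1ccccc1 | intermediate (not isolated)
13 | lithium enolate of 11 (kinetic geometry, OLi trans to the arylmethyl group) | COc1cc(C/C=C(/O[Li])OC(C)(C)C)cc(OC)c1OC | intermediate (not isolated)
14 | tert-butyl (3R)-3-[4-(benzyloxy)-3,5-dimethoxybenzyl]-4-[(4S)-4-benzyl-2-oxo-1,3-oxazolidin-3-yl]-4-oxo-2-(3,4,5-trimethoxybenzyl)butanoate, C2 epimer mixture | CC(C)(C)OC(=O)C(Cc1cc(OC)c(OC)c(OC)c1)[C@@H](Cc1cc(OC)c(OCc2ccccc2)c(OC)c1)C(=O)N1[C@@H](Cc2ccccc2)COC1=O | intermediate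
15 | tert-butyl (3R)-3-[4-(benzyloxy)-3,5-dimethoxybenzyl]-4-hydroxy-2-(3,4,5-trimethoxybenzyl)butanoate, C2 epimer mixture | CC(C)(C)OC(=O)C(Cc1cc(OC)c(OC)c(OC)c1)[C@@H](Cc1cc(OC)c(OCc2ccccc2)c(OC)c1)CO | intermediate
16 | (4R)-4-[4-(benzyloxy)-3,5-dimethoxybenzyl]-3-(3,4,5-trimethoxybenzyl)oxolan-2-one, C3 epimer mixture | COc1cc(C[C@H]2COC(=O)C2Cc2cc(OC)c(OC)c(OC)c2)cc(OC)c1OCc1ccccc1 | intermediate (not isolated)
17 | (3R,4R)-4-[4-(benzyloxy)-3,5-dimethoxybenzyl]-3-(3,4,5-trimethoxybenzyl)oxolan-2-one (trans) | COc1cc(C[C@H]2COC(=O)[C@@H]2Cc2cc(OC)c(OC)c(OC)c2)cc(OC)c1OCc1ccccc1 | intermediate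
18 | (3R,4R)-4-(4-hydroxy-3,5-dimethoxybenzyl)-3-(3,4,5-trimethoxybenzyl)oxolan-2-one (trans) | COc1cc(C[C@H]2COC(=O)[C@@H]2Cc2cc(OC)c(OC)c(OC)c2)cc(OC)c1O | target

**Step count and risks**

Total steps: 7. Longest linear sequence: 6 (steps 1, 2, 4, 5, 6 and 7, starting from 1); step 3 is a one-step side branch that joins at step 4.

The three steps most likely to fail are steps 4, 5 and 6.

Step 4 (oxidative heterocoupling). The risks are homodimers of 9 or 11, a modest yield, and incomplete facial control at C3. Any C3-epimeric pair must be removed by chromatography at 14, or by recrystallising 17, because it would become the enantiomer after step 5. The fallback builds the same C3–C4 bond in a polar, stepwise way and sets out from 9. The sodium enolate of 9 (NaN(SiMe3)2, THF, −78 °C) is alkylated with tert-butyl bromoacetate, whose α-carbon is an acceptor so that the α-halo ester plays the enolonium role. This gives tert-butyl (3R)-3-[4-(benzyloxy)-3,5-dimethoxybenzyl]-4-[(4S)-4-benzyl-2-oxo-1,3-oxazolidin-3-yl]-4-oxobutanoate F1. LiBH4 (THF, 0 °C) then gives tert-butyl (3R)-3-[4-(benzyloxy)-3,5-dimethoxybenzyl]-4-hydroxybutanoate F2, and catalytic p-TsOH in toluene closes it to (4R)-4-[4-(benzyloxy)-3,5-dimethoxybenzyl]oxolan-2-one F3. The lithium enolate of F3 (LiN(SiMe3)2, THF, −78 °C) is alkylated with commercial 3,4,5-trimethoxybenzyl bromide on the face opposite the C4 substituent, which gives the trans lactone directly and comes back to the route at 17.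

Step 5 (chemoselective LiBH4 reduction). The imide in 14 is very hindered, so hydride may attack the ring carbonyl of the auxiliary, or the alkoxide may lactonise in the flask and be over-reduced to a diol. The fallback separates auxiliary removal from reduction and sets out from 14. LiOH/H2O2 (THF/H2O, 0 °C) cleaves the exocyclic acyl group to (2R)-2-[4-(benzyloxy)-3,5-dimethoxybenzyl]-4-tert-butoxy-4-oxo-3-(3,4,5-trimethoxybenzyl)butanoic acid F4. BH3·SMe2 (THF, 0 °C) then reduces the free acid and leaves the tert-butyl ester, coming back to the route at 15.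

Step 6 (acid lactonisation and epimerisation). The tert-butyl cation could alkylate the electron-rich rings, or the hindered ester could lactonise slowly. The fallback closes the ring through the alkyl–oxygen bond instead of the acyl–oxygen bond and sets out from 15. MsCl/Et3N (CH2Cl2, 0 °C) gives tert-butyl (3R)-3-[4-(benzyloxy)-3,5-dimethoxybenzyl]-4-(methylsulfonyloxy)-2-(3,4,5-trimethoxybenzyl)butanoate F5. On warming in toluene with 2,6-lutidine, the ester carbonyl oxygen displaces the primary mesylate (5-exo-tet) and the tert-butyl group leaves as isobutene, with no strong acid present. This comes back to the route at 16, which the DBU stage of step 6 converts into 17.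

**Further compounds**

F1 | step 4 | tert-butyl (3R)-3-[4-(benzyloxy)-3,5-dimethoxybenzyl]-4-[(4S)-4-benzyl-2-oxo-1,3-oxazolidin-3-yl]-4-oxobutanoate | CC(C)(C)OC(=O)C[C@@H](Cc1cc(OC)c(OCc2ccccc2)c(OC)c1)C(=O)N1[C@@H](Cc2ccccc2)COC1=O
F2 | step 4 | tert-butyl (3R)-3-[4-(benzyloxy)-3,5-dimethoxybenzyl]-4-hydroxybutanoate | CC(C)(C)OC(=O)C[C@@H](Cc1cc(OC)c(OCc2ccccc2)c(OC)c1)CO
F3 | step 4 | (4R)-4-[4-(benzyloxy)-3,5-dimethoxybenzyl]oxolan-2-one | COc1cc(C[C@H]2COC(=O)C2)cc(OC)c1OCc1ccccc1
F4 | step 5 | (2R)-2-[4-(benzyloxy)-3,5-dimethoxybenzyl]-4-tert-butoxy-4-oxo-3-(3,4,5-trimethoxybenzyl)butanoic acid, C3 epimer mixture | CC(C)(C)OC(=O)C(Cc1cc(OC)c(OC)c(OC)c1)[C@@H](Cc1cc(OC)c(OCc2ccccc2)c(OC)c1)C(=O)O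
F5 | step 6 | tert-butyl (3R)-3-[4-(benzyloxy)-3,5-dimethoxybenzyl]-4-(methylsulfonyloxy)-2-(3,4,5-trimethoxybenzyl)butanoate, C2 epimer mixture | CC(C)(C)OC(=O)C(Cc1cc(OC)c(OC)c(OC)c1)[C@@H](Cc1cc(OC)c(OCc2ccccc2)c(OC)c1)COS(C)(=O)=O
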